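**Assumption:** the (S,S) phase-transfer catalyst in step 2 is taken to give (R)-4; if it gives the antipode, the commercial (R,R) catalyst is used and nothing else changes.

**Atom labels (Daphniphyllum numbering, used in names):** N; C1 lactam C=O; C2 ketone of the nine-membered ring; C3, C4; C5 quaternary bridge carbon (C21 = its CH2O); C6; C7 (NCH2); C8 quaternary; C9=C11 enone alkene; C10 enone C=O; C12; C13; C14 (C22 = CO2Me); C15 (OH); C16, C17; C18 (C20 = CH3); C19 (NCH2). Target = (5R,6S,8S,14R,15S,18R).

## Retrosynthetic overview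

1. Ring B is carried as an anisole: the C15–OH/C10 enone comes from oxidative dearomatization of a phenol (p-quinol) and selective C16=C17 hydrogenation; C14 comes from hydrogenation of an indene ester.
2. The nine-membered ring and quaternary C5 come from an intramolecular Michael addition (C4–C5) of a C5 aldehyde onto an N-tethered vinyl ketone; C21 comes from Wittig homologation of a C5 ketone.
3. The bridged lactam comes from Mannich/lactamization of a β-keto ester with CH2O and a chiral primary amine (C18 from (R)-3-aminoisobutyric acid).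
4. Ring A comes from Friedel–Crafts cyclodehydration of an α-keto ester; C8 comes from asymmetric alkylation of the β-keto ester of 5-methoxy-2-tetralone.
5. Ring order: B (arene) and C (tetralone) are bought → A → lactam D → nine-membered ring E → dearomatization of B.

## Route

Step 1
Reactants: 1 5-methoxy-2-tetralone
Product: 2 methyl 5-methoxy-2-oxotetralin-1-carboxylate
Conditions: NaH, (MeO)2CO, THF, 65 °C; aq. HCl
Reagents that add atoms: dimethyl carbonate, COC(=O)OC
Why: Claisen-type C-acylation of the conjugated benzylic (C1) enolate of the β-tetralone, driven by removal of the acidic β-keto ester as its enolate; no stereocentre is kept.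

Step 2
Reactants: 2 methyl 5-methoxy-2-oxotetralin-1-carboxylate; 3 methyl 2-(bromomethyl)acrylate
Product: 4 (R)-allylated β-keto ester
Conditions: 3 (1.2 equiv), (S,S)-3,4,5-trifluorophenyl-NAS bromide (Maruoka catalyst, 2 mol%), K2CO3 (s), toluene, −20 °C
Reagents that add atoms: none
Why: Asymmetric phase-transfer C-alkylation in which the chiral ammonium–enolate ion pair exposes one enolate face to the reactive allylic bromide, setting the quaternary C8 centre (R here, 8S in the target).

Step 3
Reactants: 4 (R)-allylated β-keto ester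
Product: 6 α-keto ester, via ozonide 5 (not isolated)
Conditions: O3, CH2Cl2, −78 °C (Sudan III end point); then Me2S, −78 → 23 °C
Reagents that add atoms: ozone, [O-][O+]=O
Why: Ozonolysis with reductive work-up cleaves the only alkene (the 1,1-disubstituted acrylate) to the α-keto ester without touching C8.

Step 4
Reactants: 6 α-keto ester
Product: 8 tricyclic indene diester ketone, via tertiary benzylic alcohol 7 (not isolated)
Conditions: TfOH, CH2Cl2, 0 → 23 °C
Reagents that add atoms: none
Why: Intramolecular Friedel–Crafts hydroxyalkylation by the protonated α-keto ester at the only reachable ring position (para to OMe, five-membered ring A), followed by E1 dehydration to the conjugated indene ester, whose C13=C14 bond cannot migrate because C8 is quaternary.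

Step 5
Reactants: 9 (R)-3-(Boc-amino)-2-methylpropanoic acid
Product: 10 Boc-protected Weinreb amide
Conditions: MeNHOMe·HCl, EDC·HCl, N-methylmorpholine, CH2Cl2, 0 → 23 °C
Reagents that add atoms: N,O-dimethylhydroxylamine hydrochloride, CNOC.Cl
Why: Carbodiimide amide coupling of a carbamate-protected β-amino acid, which proceeds without epimerizing the α-methyl stereocentre (the future C18, bought from the chiral pool).

Step 6
Reactants: 10 Boc-protected Weinreb amide
Product: 11 amine hydrochloride
Conditions: 4 M HCl in dioxane, 23 °C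
Reagents that add atoms: hydrogen chloride, Cl
Why: Acidolytic Boc cleavage (loss of isobutene and CO2) gives the ammonium salt needed for the Mannich step and leaves the stereocentre untouched.

Step 7
Reactants: 8 tricyclic indene diester ketone; 11 amine hydrochloride
Product: 13 bridged keto lactam, via Mannich base 12 (not isolated)
Conditions: (CH2O)n, EtOH, 70 °C; then Et3N, toluene, 80 °C
Reagents that add atoms: formaldehyde (as paraformaldehyde), C=O
Why: Mannich reaction at C6, the only enolizable position of the ketone, followed by lactamization of the secondary amine onto the C1 ester; C6 is epimerizable α to the ketone, so only the epimer with CH2N cis to C1 can bridge and C6 is set by C8.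

Step 8
Reactants: 13 bridged keto lactam
Product: 14 methyl enol ether (E/Z mixture)
Conditions: Ph3P(CH2OMe)Cl, NaHMDS, THF, 0 °C; then 13, 0 → 40 °C
Reagents that add atoms: (methoxymethyl)triphenylphosphonium chloride, COC[P+](c1ccccc1)(c1ccccc1)c1ccccc1.[Cl-]
Why: Wittig methoxymethylenation of the non-enolizable bridging C5 ketone adds C21, while the esters, lactam and Weinreb amide are inert to the ylide.

Step 9
Reactants: 14 methyl enol ether
Product: 15 vinyl ketone
Conditions: CH2=CHMgBr, THF, −40 → 0 °C; cold aq. NH4Cl
Reagents that add atoms: vinylmagnesium bromide, C=C[Mg]Br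
Why: Weinreb ketone synthesis, in which the stable magnesium chelate prevents over-addition, the hindered conjugated ester and lactam react more slowly, and C18 is not enolized at this temperature.

Step 10
Reactants: 15 vinyl ketone
Product: 17 pentacyclic keto aldehyde, via C5 aldehyde 16 (not isolated)
Conditions: 1 M HCl, THF, 23 °C; then pyrrolidine (0.3 equiv), AcOH (0.3 equiv), MeCN (2 mM), 40 °C
Reagents that add atoms: water, O
Why: Enol ether hydrolysis, then an intramolecular enamine Michael addition of the aldehyde (both C5 epimers converge) to the vinyl ketone; the N-anchored tether reaches C5 only from the lactam side, so C4 enters syn to N and the CHO ends up over the arene, which sets the quaternary C5 centre and closes the nine-membered ring.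

Step 11
Reactants: 17 pentacyclic keto aldehyde
Product: 18 primary alcohol
Conditions: NaBH4, EtOH/CH2Cl2, −78 → −40 °C; aq. NH4Cl
Reagents that add atoms: none
Why: Chemoselective borohydride reduction, the aldehyde being reduced far faster than the medium-ring ketone at low temperature, with no change at any stereocentre.

Step 12
Reactants: 18 primary alcohol
Product: 19 acetate
Conditions: Ac2O, pyridine, DMAP (cat.), CH2Cl2, 23 °C
Reagents that add atoms: acetic anhydride, CC(=O)OC(C)=O
Why: DMAP-catalysed O-acetylation of the only hydroxyl group, which also prevents it from trapping the phenoxenium ion in step 15.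

Step 13
Reactants: 19 acetate
Product: 20 indane ester
Conditions: H2 (1 atm), 10% Pd/C, EtOAc, 23 °C
Reagents that add atoms: none
Why: Heterogeneous syn-hydrogenation of the conjugated C13=C14 bond from the face anti to the C5 bridge (whose axial CH2OAc lies over C8/C9), placing H-14 on the lactam-carbonyl face and CO2Me on the opposite face (14R).

Step 14
Reactants: 20 indane ester
Product: 21 phenol
Conditions: BBr3, CH2Cl2, −78 → −10 °C; H2O quench
Reagents that add atoms: none
Why: Lewis-acid aryl methyl ether cleavage (bromide attacks the O-methyl of the ArO(Me)–BBr3 adduct), run cold so that the methyl ester, acetate, lactam and ketone survive.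

Step 15
Reactants: 21 phenol
Product: 22 p-quinol dienone
Conditions: PhI(OAc)2, MeCN/H2O 3:1, 0 °C
Reagents that add atoms: water, O
Why: Hypervalent-iodine oxidative dearomatization of the para-alkyl phenol, with water adding at C15 anti to the adjacent C14–CO2Me and the CH2OAc-bearing bridge, giving the tertiary alcohol trans to the ester (15S).

Step 16
Reactants: 22 p-quinol dienone
Product: 23 target CNP0211170.1
Conditions: H2 (1 atm), RhCl(PPh3)3 (10 mol%), benzene, 23 °C
Reagents that add atoms: none
Why: Wilkinson hydrogenation reduces only the cis-disubstituted C16=C17 bond of the cross-conjugated dienone and leaves the tetrasubstituted C9=C11 enone and all stereocentres untouched.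

## Compound list

1 | 5-methoxy-3,4-dihydronaphthalen-2(1H)-one (5-methoxy-2-tetralone) | COc1cccc2c1CCC(=O)C2 | starting material
2 | methyl 5-methoxy-2-oxo-1,2,3,4-tetrahydronaphthalene-1-carboxylate (racemic, largely enol) | COC(=O)C1C(=O)CCc2c1cccc2OC | intermediate
3 | methyl 2-(bromomethyl)acrylate | C=C(CBr)C(=O)OC | starting material
4 | methyl (R)-5-methoxy-1-[2-(methoxycarbonyl)allyl]-2-oxo-1,2,3,4-tetrahydronaphthalene-1-carboxylate | COC(=O)C(=C)C[C@]1(C(=O)OC)C(=O)CCc2c1cccc2OC | intermediate
5 | ozonide (1,2,4-trioxolane) of the acrylate C=C of 4 | COC(=O)C1(C[C@]2(C(=O)OC)C(=O)CCc3c2cccc3OC)OCOO1 | intermediate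
6 | methyl (R)-5-methoxy-1-(3-methoxy-2,3-dioxopropyl)-2-oxo-1,2,3,4-tetrahydronaphthalene-1-carboxylate | COC(=O)C(=O)C[C@]1(C(=O)OC)C(=O)CCc2c1cccc2OC | intermediate
7 | dimethyl (2aR)-1-hydroxy-6-methoxy-3-oxo-1,2,2a,3,4,5-hexahydroacenaphthylene-1,2a-dicarboxylate (both C1 epimers) | COC(=O)C1(O)C[C@]2(C(=O)OC)C(=O)CCc3c2c1ccc3OC | intermediate
8 | dimethyl (R)-6-methoxy-3-oxo-2a,3,4,5-tetrahydroacenaphthylene-1,2a-dicarboxylate (C13=C14 indene ester, C5 ketone, C1 ester on C8) | COC(=O)C1=C[C@]2(C(=O)OC)C(=O)CCc3c2c1ccc3OC | intermediate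
9 | (R)-3-[(tert-butoxycarbonyl)amino]-2-methylpropanoic acid | OC(=O)[C@H](C)CNC(=O)OC(C)(C)C | starting material
10 | tert-butyl (R)-[3-(methoxy(methyl)amino)-2-methyl-3-oxopropyl]carbamate | CON(C)C(=O)[C@H](C)CNC(=O)OC(C)(C)C | intermediate
11 | (R)-3-amino-N-methoxy-N,2-dimethylpropanamide hydrochloride | Cl.CON(C)C(=O)[C@H](C)CN | intermediate
12 | Mannich base: 8 carrying at C6 (α to the ketone, both epimers) a CH2NH–CH2CH(CH3)C(O)N(OMe)CH3 group, side chain (R) | COC(=O)C1=C[C@]2(C(=O)OC)C(=O)C(CNC[C@@H](C)C(=O)N(C)OC)Cc3c2c1ccc3OC | intermediate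
13 | bridged keto lactam: N–C1(=O)–C8 and N–C7–C6 closed (2-azabicyclo[3.3.1]nonane-3,9-dione on the methoxy-indene ester), C5 ketone; N bears (R)-CH2CH(CH3)C(O)N(OMe)CH3; C6 and C8 arranged as in the target | COC(=O)C1=C[C@@]23C(=O)N(C[C@@H](C)C(=O)N(C)OC)C[C@@H](Cc4c2c1ccc4OC)C3=O | intermediate
14 | 13 with C5=CH–OCH3 (methyl enol ether, E/Z mixture) in place of the C5 ketone | COC(=O)C1=C[C@@]23C(=O)N(C[C@@H](C)C(=O)N(C)OC)C[C@@H](Cc4c2c1ccc4OC)C3=COC | intermediate
15 | 14 with the Weinreb amide replaced by a vinyl ketone: N–CH2–CH(CH3)–C(O)–CH=CH2, (R) | COC(=O)C1=C[C@@]23C(=O)N(C[C@@H](C)C(=O)C=C)C[C@@H](Cc4c2c1ccc4OC)C3=COC | intermediate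
16 | C5–CHO aldehyde from hydrolysis of 15 (both C5 epimers) | COC(=O)C1=C[C@@]23C(=O)N(C[C@@H](C)C(=O)C=C)C[C@@H](Cc4c2c1ccc4OC)C3C=O | intermediate
17 | pentacyclic keto aldehyde: C4–C5 bond closed (nine-membered ring N–C19–C18–C2(=O)–C3–C4–C5), quaternary C5 bearing CHO (C21) on the arene side; C18 (R) | COC(=O)C1=C[C@@]23C(=O)N4C[C@@H](Cc5c2c1ccc5OC)[C@]3(C=O)CCC(=O)[C@H](C)C4 | intermediate
18 | primary alcohol (C21–OH) from 17 | COC(=O)C1=C[C@@]23C(=O)N4C[C@@H](Cc5c2c1ccc5OC)[C@]3(CO)CCC(=O)[C@H](C)C4 | intermediate
19 | acetate (C21–OAc) of 18 | COC(=O)C1=C[C@@]23C(=O)N4C[C@@H](Cc5c2c1ccc5OC)[C@]3(COC(C)=O)CCC(=O)[C@H](C)C4 | intermediate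
20 | indane ester: C13–C14 saturated, H-14 on the lactam-carbonyl face, CO2Me on the C5-bridge face (14R); aryl OMe | COC(=O)[C@@H]1C[C@@]23C(=O)N4C[C@@H](Cc5c2c1ccc5OC)[C@]3(COC(C)=O)CCC(=O)[C@H](C)C4 | intermediate
21 | phenol (C10–OH) from 20 | COC(=O)[C@@H]1C[C@@]23C(=O)N4C[C@@H](Cc5c2c1ccc5O)[C@]3(COC(C)=O)CCC(=O)[C@H](C)C4 | intermediate
22 | p-quinol dienone: C10=O, C9=C11, C16=C17, tertiary C15–OH trans to the C14 ester (15S) | COC(=O)[C@@H]1C[C@@]23C(=O)N4C[C@@H](CC5=C2[C@]1(O)C=CC5=O)[C@]3(COC(C)=O)CCC(=O)[C@H](C)C4 | intermediate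
23 | CNP0211170.1 (5R,6S,8S,14R,15S,18R) | COC(=O)[C@@H]1C[C@@]23C(=O)N4C[C@@H](CC5=C2[C@]1(O)CCC5=O)[C@]3(COC(C)=O)CCC(=O)[C@H](C)C4 | target

## Step count and risks

Total steps: 16. Longest linear sequence: 14 steps (compound 1 to 23 through steps 1–4 and 7–16); the two-step amine branch (steps 5–6) joins at step 7.

The three steps most likely to fail:

Step 10 is the most uncertain: it closes a nine-membered ring while forming a quaternary carbon next to another quaternary carbon, and the amine catalyst could also epimerize C18 or trigger a transannular aldol. The fallback sets out from 15 and uses the enol ether itself as the nucleophile instead of unmasking the aldehyde. Yb(fod)3 (10 mol%) or Me2AlCl in CH2Cl2 brings about an intramolecular inverse-electron-demand hetero-Diels–Alder reaction between the vinyl ketone (oxadiene) and the enol ether. This gives the bridged 2-methoxy-3,4-dihydro-2H-pyran acetal F1 with the same tether-enforced C5 configuration. PPTS in wet acetone then hydrolyses F1, and the route is rejoined at 17.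

Step 7 may stall at the Mannich base, over-alkylate the primary amine, or lose material by retro-Claisen opening of the β-keto ester. The fallback sets out from 8 and separates the two events. Gras α-methylenation ((CH2O)n, N-methylanilinium trifluoroacetate, THF, 65 °C) gives the isolable C6 exo-methylene ketone F2. Aza-Michael addition of 11 (freed with iPr2NEt, MeOH, 0 → 23 °C) followed by heating in toluene closes the lactam and returns to 13.

Step 15 may give a quinone methide instead (loss of the acidic benzylic H-14 from the phenoxenium ion), or add water from the wrong face. The fallback sets out from 21 and avoids the cation. Oxone/NaHCO3 in MeCN–H2O generates singlet oxygen, which adds to the phenolate para position to give the C15 hydroperoxide (p-peroxyquinol) F3. Me2S reduces F3 to 22.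

Further compounds
F1 | step 10 | bridged 2-methoxy-3,4-dihydro-2H-pyran acetal (C4–C5 and O–C21 closed, C2=C3 enol ether, C21 epimers) | COC(=O)C1=C[C@@]23C(=O)N4C[C@@H](Cc5c2c1ccc5OC)[C@]3(C(OC)O6)CC=C6[C@H](C)C4
F2 | step 7 | C6 exo-methylene ketone of 8 | COC(=O)C1=C[C@]2(C(=O)OC)C(=O)C(=C)Cc3c2c1ccc3OC
F3 | step 15 | C15 hydroperoxide (p-peroxyquinol) of 21 | COC(=O)[C@@H]1C[C@@]23C(=O)N4C[C@@H](CC5=C2[C@]1(OO)C=CC5=O)[C@]3(COC(C)=O)CCC(=O)[C@H](C)C4
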